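The quinone ring (C1–C4, C4a, C8a) is opened at C1–C2 and C4–C4a. Its only substituent, C1', bears an oxygen that is 1,3-related through C2 to the C1 oxygen, so the two oxygens can be bridged by a one-carbon acetal. The key step is an intramolecular Dötz benzannulation of an aryl(alkoxy)carbene chromium complex whose alkoxy group is this O–CH2–O–C1' tether to the chiral propargylic carbinol. In one operation the carbene carbon (C1) bonds to the internal alkyne carbon (C2), and a CO ligand, inserted as C4 next to C3, closes onto the free ortho carbon (C4a) of the hydroquinone ring. Oxidative work-up gives the quinone and excises the tether.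

Key step: step 8

Remark: C1' is the side-chain carbinol carbon and is (R) in every chiral compound of the route; CO ligands on chromium are drawn as Cr=C=O in the SMILES strings.

Step 1
Reactants: 1 4-methylpent-3-enoic acid
Product: 2 N-methoxy-N,4-dimethylpent-3-enamide
Conditions: CDI, CH2Cl2, rt; then MeNH(OMe)·HCl, rt
Reagents that add atoms: N,O-dimethylhydroxylamine hydrochloride, CNOC.Cl
Why: Amidation through the acyl imidazolide (Weinreb amide formation) needs no strong base, so the β,γ-double bond should stay out of conjugation.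

Step 2
Reactants: 2 N-methoxy-N,4-dimethylpent-3-enamide; 3 ethynyl(trimethyl)silane
Product: 4 6-methyl-1-(trimethylsilyl)hept-5-en-1-yn-3-one
Conditions: 3, n-BuLi, THF, −78 °C; then 2, −78 → 0 °C; aq NH4Cl
Reagents that add atoms: none
Why: Weinreb ketone synthesis, in which the chelated tetrahedral adduct should block a second addition of the lithium acetylide.

Step 3
Reactants: 4 6-methyl-1-(trimethylsilyl)hept-5-en-1-yn-3-one
Product: 6 (3R)-6-methylhept-5-en-1-yn-3-ol, via silyl carbinol 5 (not isolated)
Conditions: RuCl[(R,R)-TsDPEN](p-cymene) (1 mol%), i-PrOH, rt; evaporate; then K2CO3, MeOH, 0 °C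
Reagents that add atoms: none
Why: Noyori asymmetric transfer hydrogenation of the alkynyl ketone, in which the alkynyl group takes the place of the aryl group in the CH/π-controlled transition state so that the (R,R)-catalyst should give the (R)-carbinol, followed by base-mediated methanolysis of the alkynyl C–Si bond.

Step 4
Reactants: 6 (3R)-6-methylhept-5-en-1-yn-3-ol
Product: 7 (3R)-3-(methoxymethoxy)-6-methylhept-5-en-1-yne
Conditions: MOMCl, i-Pr2NEt, CH2Cl2, 0 °C → rt
Reagents that add atoms: chloromethyl methyl ether, COCCl
Why: O-alkylation of the carbinol (acetal formation) breaks no bond at C3, so the configuration is kept.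

Step 5
Reactants: 8 hydroquinone
Product: 9 1,4-bis(methoxymethoxy)benzene
Conditions: NaH, MOMCl, DMF, 0 °C → rt
Reagents that add atoms: chloromethyl methyl ether, COCCl
Why: Williamson-type O-alkylation of both phenoxides installs ethers that direct the later lithiation and come off under mild Lewis acid.

Step 6
Reactants: 9 1,4-bis(methoxymethoxy)benzene; 10 hexacarbonylchromium
Product: 12 tetramethylammonium pentacarbonyl{[2,5-bis(methoxymethoxy)phenyl](oxido)methylidene}chromate, via lithium acyl chromate 11 (not isolated)
Conditions: n-BuLi, TMEDA, THF, 0 °C; Cr(CO)6, 0 °C → rt; then Me4NBr, H2O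
Reagents that add atoms: tetramethylammonium bromide, C[N+](C)(C)C.[Br-]
Why: Directed ortho-lithiation next to a methoxymethoxy group, addition of the aryllithium to a CO ligand (first half of the Fischer carbene synthesis) and cation exchange should give the air-stable ammonium acylate.

Step 7
Reactants: 7 (3R)-3-(methoxymethoxy)-6-methylhept-5-en-1-yne; 12 tetramethylammonium pentacarbonyl{[2,5-bis(methoxymethoxy)phenyl](oxido)methylidene}chromate
Product: 14 pentacarbonyl{[2,5-bis(methoxymethoxy)phenyl]({[(3R)-6-methylhept-5-en-1-yn-3-yl]oxy}methoxy)methylidene}chromium, via bromomethyl ether 13 (not isolated)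
Conditions: 7, Me2BBr, CH2Cl2, −78 °C; then 12, −78 → −20 °C
Reagents that add atoms: none
Why: Boron-bromide cleavage of the methoxymethyl acetal at its methoxy oxygen should give the α-bromo ether, a hard oxocarbenium-type electrophile that O-alkylates the acyl chromate as the oxonium salts and alkyl triflates of the Fischer carbene synthesis do, and no bond to the stereocenter is touched.

Step 8
Reactants: 14 pentacarbonyl{[2,5-bis(methoxymethoxy)phenyl]({[(3R)-6-methylhept-5-en-1-yn-3-yl]oxy}methoxy)methylidene}chromium
Product: 16 2-[(1R)-1-hydroxy-4-methylpent-3-en-1-yl]-5,8-bis(methoxymethoxy)naphthalene-1,4-dione, via tethered naphthol 15 (not isolated)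
Conditions: THF (0.005 M), 60 °C, Ar; then (NH4)2Ce(NO3)6, MeCN/H2O, 0 °C
Reagents that add atoms: water, O
Why: Loss of one CO lets the tethered alkyne coordinate and insert into the Cr=C bond, which joins the carbene carbon (C1) to the internal alkyne carbon (C2); CO insertion at the new carbene carbon (C3) then gives an aryl-vinylketene whose ketene carbon (C4) closes onto the free ortho carbon (C4a) and, after tautomerization, gives naphthol 15. The closest known reaction is the Dötz benzannulation in its intramolecular form with the alkyne tethered through the carbene oxygen. The 1,3-dioxine ring closes in the exo sense at the proximal alkyne carbon (six-membered, C1–O–CH2–O–C1'–C2), and the carbocycle closes by thermal 6π-electrocyclization of the vinylketene onto the arene. No stereocenter is formed; C1' is a spectator, none of its bonds is broken, and the (R) configuration should be carried through. The step needs the regiochemistry opposite to the steric preference of the intermolecular reaction, and the three-atom acetal tether secures it because insertion at the proximal alkyne carbon is the only closure it allows and because it holds the aryl group cis to the new carbene carbon, while the arene offers only one free ortho position. (NH4)2Ce(NO3)6 then oxidizes the 4-alkoxy-1-naphthol to the quinone, which releases the acetal carbon as formaldehyde and frees the C1' hydroxyl.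

Step 9
Reactants: 17 2-bromo-3-methylbut-2-ene; 18 ethyl bromoacetate
Product: 20 ethyl 3,4-dimethylpent-3-enoate, via Reformatsky reagent 19 (not isolated)
Conditions: 18, Zn (TMSCl-activated), THF, 40 °C; then 17, Pd2(dba)3 (1 mol%), XPhos (4 mol%), THF, 60 °C
Reagents that add atoms: none
Why: Negishi-type cross-coupling of the zinc ester enolate with the vinyl bromide should place the double bond directly in the tetrasubstituted β,γ-position, with no elimination that could give the conjugated isomer.

Step 10
Reactants: 20 ethyl 3,4-dimethylpent-3-enoate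
Product: 21 3,4-dimethylpent-3-enoic acid
Conditions: LiOH, THF/H2O, 0 °C → rt; then 1 M HCl
Reagents that add atoms: lithium hydroxide, [Li+].[OH-]
Why: Saponification at low temperature, where acyl substitution should outrun enolization and leave the alkene in place.

Step 11
Reactants: 16 2-[(1R)-1-hydroxy-4-methylpent-3-en-1-yl]-5,8-bis(methoxymethoxy)naphthalene-1,4-dione; 21 3,4-dimethylpent-3-enoic acid
Product: 22 (1R)-1-[5,8-bis(methoxymethoxy)-1,4-dioxo-1,4-dihydronaphthalen-2-yl]-4-methylpent-3-en-1-yl 3,4-dimethylpent-3-enoate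
Conditions: DCC, DMAP (cat.), CH2Cl2, 0 °C → rt
Reagents that add atoms: none
Why: Steglich esterification of the only free hydroxyl acylates at oxygen and therefore keeps the (R) configuration.

Step 12
Reactants: 22 (1R)-1-[5,8-bis(methoxymethoxy)-1,4-dioxo-1,4-dihydronaphthalen-2-yl]-4-methylpent-3-en-1-yl 3,4-dimethylpent-3-enoate
Product: 23 (1R)-1-(5,8-dihydroxy-1,4-dioxo-1,4-dihydronaphthalen-2-yl)-4-methylpent-3-en-1-yl 3,4-dimethylpent-3-enoate
Conditions: MgBr2·OEt2, Et2O/CH2Cl2, 0 °C → rt; aq NH4Cl
Reagents that add atoms: none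
Why: Chelation-assisted Lewis acid cleavage of the two acetal ethers peri to the quinone carbonyls (deprotection) should free the naphthazarin under conditions that spare the alkenes and the ester.

Compound list
1 | 4-methylpent-3-enoic acid | CC(C)=CCC(=O)O | starting material
2 | N-methoxy-N,4-dimethylpent-3-enamide | CC(C)=CCC(=O)N(C)OC | intermediate
3 | ethynyl(trimethyl)silane | C#C[Si](C)(C)C | starting material
4 | 6-methyl-1-(trimethylsilyl)hept-5-en-1-yn-3-one | CC(C)=CCC(=O)C#C[Si](C)(C)C | intermediate
5 | (3R)-6-methyl-1-(trimethylsilyl)hept-5-en-1-yn-3-ol | CC(C)=CC[C@@H](O)C#C[Si](C)(C)C | intermediate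
6 | (3R)-6-methylhept-5-en-1-yn-3-ol | CC(C)=CC[C@@H](O)C#C | intermediate
7 | (3R)-3-(methoxymethoxy)-6-methylhept-5-en-1-yne | CC(C)=CC[C@@H](OCOC)C#C | intermediate
8 | hydroquinone | Oc1ccc(O)cc1 | starting material
9 | 1,4-bis(methoxymethoxy)benzene | COCOc1ccc(OCOC)cc1 | intermediate
10 | hexacarbonylchromium, Cr(CO)6 | O=C=[Cr](=C=O)(=C=O)(=C=O)(=C=O)=C=O | starting material
11 | lithium pentacarbonyl{[2,5-bis(methoxymethoxy)phenyl](oxido)methylidene}chromate | [Li+].[O-]C(c1cc(OCOC)ccc1OCOC)=[Cr](=C=O)(=C=O)(=C=O)(=C=O)=C=O | intermediate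
12 | tetramethylammonium pentacarbonyl{[2,5-bis(methoxymethoxy)phenyl](oxido)methylidene}chromate | C[N+](C)(C)C.[O-]C(c1cc(OCOC)ccc1OCOC)=[Cr](=C=O)(=C=O)(=C=O)(=C=O)=C=O | intermediate
13 | (3R)-3-(bromomethoxy)-6-methylhept-5-en-1-yne | CC(C)=CC[C@@H](OCBr)C#C | intermediate
14 | pentacarbonyl{[2,5-bis(methoxymethoxy)phenyl]({[(3R)-6-methylhept-5-en-1-yn-3-yl]oxy}methoxy)methylidene}chromium (carbene carbon bears the aryl group and the O–CH2–O–C1' acetal) | CC(C)=CC[C@@H](OCOC(c1cc(OCOC)ccc1OCOC)=[Cr](=C=O)(=C=O)(=C=O)(=C=O)=C=O)C#C | intermediate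
15 | (4R)-7,10-bis(methoxymethoxy)-4-(3-methylbut-2-en-1-yl)-4H-naphtho[1,2-d][1,3]dioxin-6-ol (1-naphthol whose C4 oxygen and C3 carbon are bridged by O–CH2–O–CH(prenyl)) | CC(C)=CC[C@H]1OCOc2c1cc(O)c1c(OCOC)ccc(OCOC)c21 | intermediate
16 | 2-[(1R)-1-hydroxy-4-methylpent-3-en-1-yl]-5,8-bis(methoxymethoxy)naphthalene-1,4-dione | CC(C)=CC[C@@H](O)C1=CC(=O)c2c(OCOC)ccc(OCOC)c2C1=O | intermediate
17 | 2-bromo-3-methylbut-2-ene | CC(C)=C(C)Br | starting material
18 | ethyl bromoacetate | CCOC(=O)CBr | starting material
19 | bromo(2-ethoxy-2-oxoethyl)zinc | CCOC(=O)C[Zn]Br | intermediate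
20 | ethyl 3,4-dimethylpent-3-enoate | CCOC(=O)CC(C)=C(C)C | intermediate
21 | 3,4-dimethylpent-3-enoic acid | OC(=O)CC(C)=C(C)C | intermediate
22 | (1R)-1-[5,8-bis(methoxymethoxy)-1,4-dioxo-1,4-dihydronaphthalen-2-yl]-4-methylpent-3-en-1-yl 3,4-dimethylpent-3-enoate | CC(C)=CC[C@@H](OC(=O)CC(C)=C(C)C)C1=CC(=O)c2c(OCOC)ccc(OCOC)c2C1=O | intermediate
23 | (1R)-1-(5,8-dihydroxy-1,4-dioxo-1,4-dihydronaphthalen-2-yl)-4-methylpent-3-en-1-yl 3,4-dimethylpent-3-enoate | CC(C)=CC[C@@H](OC(=O)CC(C)=C(C)C)C1=CC(=O)c2c(O)ccc(O)c2C1=O | target

Total steps: 12. Longest linear sequence: 8 steps (steps 1, 2, 3, 4, 7, 8, 11, 12).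

Steps most likely to fail

Step 8. After alkyne insertion the vinylcarbene may close onto the arene without taking up CO (cyclopentannulation), or the acetal-bound carbene ligand may be cleaved thermally or by adventitious water before insertion. The fallback gives up the tether and runs the benzannulation between two components; it sets out from 12 and 6 and comes back at 16. Salt 12 would be O-methylated with Me3OBF4 in CH2Cl2 to the methoxycarbene complex pentacarbonyl{[2,5-bis(methoxymethoxy)phenyl](methoxy)methylidene}chromium F1. Alcohol 6 would be silylated (TBSCl, imidazole, DMF) to (3R)-3-(tert-butyldimethylsilyloxy)-6-methylhept-5-en-1-yne F2. Heating F1 with F2 in THF at 50 °C (intermolecular Dötz benzannulation, side chain next to the new hydroxyl) should give 2-[(1R)-1-(tert-butyldimethylsilyloxy)-4-methylpent-3-en-1-yl]-4-methoxy-5,8-bis(methoxymethoxy)naphthalen-1-ol F3. Oxidation in the same flask with (NH4)2Ce(NO3)6 should give the quinone silyl ether 2-[(1R)-1-(tert-butyldimethylsilyloxy)-4-methylpent-3-en-1-yl]-5,8-bis(methoxymethoxy)naphthalene-1,4-dione F4, and HF·pyridine in THF should free the carbinol to give 16.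

Step 7. O-alkylation of the weakly nucleophilic acylate by the α-bromo ether may be outrun by bromoboration of the terminal alkyne or by boron-induced breakdown of the acylate. The fallback builds the same acetal by acyl exchange at the carbene carbon instead of alkylation at oxygen; it sets out from 12 and 6 and comes back at 14. Salt 12 would be treated with acetyl bromide in CH2Cl2 at −40 °C to give the acyloxycarbene complex pentacarbonyl{(acetyloxy)[2,5-bis(methoxymethoxy)phenyl]methylidene}chromium F5. Alcohol 6 would be stirred with anhydrous monomeric formaldehyde in CH2Cl2 to give the hemiformal {[(3R)-6-methylhept-5-en-1-yn-3-yl]oxy}methanol F6. The unhindered primary hydroxyl of F6 should displace acetate from F5 (alcoholysis of an acyloxycarbene) and give 14.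

Step 12. During acetal cleavage the Lewis acid may also ionize the side-chain ester next to the quinone or protonate the tri- and tetrasubstituted alkenes. The fallback reverses the order of the last two steps so that no ester is present during deprotection; it sets out from 16 and comes back at 23. Compound 16 would be deprotected with MgBr2·OEt2 (or dilute HCl in THF) to 5,8-dihydroxy-2-[(1R)-1-hydroxy-4-methylpent-3-en-1-yl]naphthalene-1,4-dione F7. Steglich esterification of F7 with 21 (DCC, DMAP, CH2Cl2) should then acylate only the side-chain hydroxyl, because the chelated peri-hydroxyls of the naphthazarin are unreactive, and give 23.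

Further compounds
F1 | step 8 | pentacarbonyl{[2,5-bis(methoxymethoxy)phenyl](methoxy)methylidene}chromium | COC(c1cc(OCOC)ccc1OCOC)=[Cr](=C=O)(=C=O)(=C=O)(=C=O)=C=O
F2 | step 8 | (3R)-3-(tert-butyldimethylsilyloxy)-6-methylhept-5-en-1-yne | CC(C)=CC[C@@H](O[Si](C)(C)C(C)(C)C)C#C
F3 | step 8 | 2-[(1R)-1-(tert-butyldimethylsilyloxy)-4-methylpent-3-en-1-yl]-4-methoxy-5,8-bis(methoxymethoxy)naphthalen-1-ol | CC(C)=CC[C@@H](O[Si](C)(C)C(C)(C)C)c1cc(OC)c2c(OCOC)ccc(OCOC)c2c1O
F4 | step 8 | 2-[(1R)-1-(tert-butyldimethylsilyloxy)-4-methylpent-3-en-1-yl]-5,8-bis(methoxymethoxy)naphthalene-1,4-dione | CC(C)=CC[C@@H](O[Si](C)(C)C(C)(C)C)C1=CC(=O)c2c(OCOC)ccc(OCOC)c2C1=O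
F5 | step 7 | pentacarbonyl{(acetyloxy)[2,5-bis(methoxymethoxy)phenyl]methylidene}chromium | CC(=O)OC(c1cc(OCOC)ccc1OCOC)=[Cr](=C=O)(=C=O)(=C=O)(=C=O)=C=O
F6 | step 7 | {[(3R)-6-methylhept-5-en-1-yn-3-yl]oxy}methanol | CC(C)=CC[C@@H](OCO)C#C
F7 | step 12 | 5,8-dihydroxy-2-[(1R)-1-hydroxy-4-methylpent-3-en-1-yl]naphthalene-1,4-dione | CC(C)=CC[C@@H](O)C1=CC(=O)c2c(O)ccc(O)c2C1=O
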